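(Its constants belong to no real substance; no experiment stands behind them.)

The invariant of a flask with its starting material in from the start is the logarithm of the fraction left, divided by the share of catalyst spent.

the same everywhere: free enzyme 6.5 × 10⁻⁴ mol%; time 6.0 h
- summer: starting material 0.20 M; second substrate 1.10 equiv; everything together at the start
- winter: starting material 0.20 M; second substrate 1.10 equiv (fed, over 4.0 h); all else is in the flask from the start; the feed brings no volume worth counting
- midnight: starting material 0.20 M (fed, over 4.0 h); second substrate 1.10 equiv; all else is in the flask from the start; the feed brings no volume worth counting

    second substrate + loaded enzyme ⇌ second complex (K1 = 7.9 /M, k1 = 2.0 × 10⁵ /M/min)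
    free enzyme → spent catalyst (k2 = 0.018 /min)
    starting material + free enzyme ⇌ first complex (K3 = 2.1 /M, k3 = 1.4 × 10⁵ /M/min)
    first complex → loaded enzyme + first product (k4 = 42000 /min)
    second complex ⇌ free enzyme + target (K5 = 0.40 M, k5 = 840 /min)

- the flask with the highest amount of target, in percent of the starting material charged ("all alike" if they lie within 1.5 percentage points) (summer / winter / midnight / all alike)
- final target, as a percentage of the starting material charged, in summer
- final target, as a percentage of the starting material charged, in winter
- final target, as a percentage of the starting material charged, in midnight

You take over at the start, with 1.30 × 10⁻⁶ M of catalyst in each flask. Free enzyme can die at 0.018 /min, or it can take starting material and get past the first complex, with this constant: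

1.4 × 10⁵ /M/min × 42000 /min / (42000 /min + 66700 /min) = 54100 /M/min

Starting material falls at that constant times its concentration times free enzyme, and catalyst dies at 0.018 /min times free enzyme. Free enzyme cancels, and the second substrate does not enter this relation, though it does enter the share spent:

reach = 54100 /M/min × 1.30 × 10⁻⁶ M / 0.018 /min = 3.91

fraction left = exp(−reach × share spent)

The reach is the partition ratio, turnovers per death, divided by the starting material present per catalyst. With its whole catalyst spent, this reckoning puts summer at 2.01% left.

Now the share spent. In the steady round at the start of summer, before target has built up, second complex per free enzyme is:

54100 /M/min × 0.20 M / 840 /min = 12.9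

In that same round, loaded enzyme per free enzyme is 7.66 and first complex per free enzyme is 0.258, so:

free share of living catalyst = 1 / (1 + 12.9 + 7.66 + 0.258) = 4.59%

Held through 6.0 h, that share leaves 25.7% spent, so you will find about 63.4% target in summer.

Leave the starting material in at the start. In summer the odds of going on against dying begin at 6.01 × 10⁵ and fall with its concentration, and midnight begins with none in the flask. Winter's feed leaves the reach as it is.

The forecast names summer, with 73%, 62% and 48% for summer, winter and midnight, higher than mine for summer. For midnight it argues that “low starting material leaves the enzyme free and exposed to deactivation”.

The flasks give 73.9%, 62.3% and 46.9% in that order, so summer stands highest, as forecast.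

Summer has 34.4% of its catalyst spent at 6.00 h, above my 25.7%, and the reach turns that share into 26.1% left, against 26.1% read. In the neighbour with 0.50 M of starting material, the same loading lifts the reach to 9.77, and its 30.2% spent at 6.00 h gives 5.24% left, against 5.24% read.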